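A small charge of second catalyst, 19 mol% of the substrate, opens a slow drain on the intermediate while the free catalyst fills it, and I want the moment at which the drain catches the fill.

in all of them: substrate 0.30 M; free catalyst 10 mol%
- north-east: partner 1.1 equiv; second catalyst 9.5 mol%; run made earlier
- south: partner 1.1 equiv; second catalyst 38 mol%; run made earlier
- flask: partner 1.10 equiv; second catalyst 19 mol%; time 50 h

| run | time / h | intermediate / % | target / % |
|---|---|---|---|
| north-east | 0.833 | 65.1 | 0.7 |
| north-east | 3.00 | 95.1 | 2.5 |
| north-east | 15.0 | 87.5 | 12.5 |
| north-east | 60.0 | 78.3 | 21.9 |
| south | 0.833 | 64.2 | 1.8 |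
| south | 3.00 | 88.0 | 10.1 |
| south | 15.0 | 69.0 | 30.8 |
| south | 60.0 | 62.0 | 37.6 |

(each reading ± 0.3 percentage points)

- time up to 50 h at which intermediate stands highest
- the amount of intermediate, in percent of the substrate charged, at that time

- the earlier runs were read with a standard deviation of 0.3 percentage points

At the first reading 34.2 % of the substrate is unaccounted for in the north-east run and 34.0 % in the south run. So I take the fill as pseudo-first-order, with rate constant 1.29 h⁻¹ and half-life 0.538 h, the same at both loadings of second catalyst.

Target at 3.00 h stands 4.04 times higher in the south run, for 4.00 times the loading. Allowing for a lag of one fill lifetime, the south reading scales to a drain of 0.0227 h⁻¹ in this flask.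

The fill therefore starts faster than the drain by a factor of 56.8, and it falls by a factor of 2 each half-life. The south run's hourly target gain drops by a factor of 11.4, but that is read after 3.00 h, so for these early hours I hold the drain constant.

In this flask the fill needs 5.83 half-lives to sink to the drain, the peak count. That puts my peak at 3.14 h. My shortfall there, substrate and target together, is drain times time, 7.12 %, which leaves 92.9 % intermediate.

The forecast gives 3.2 h and 92.9 %, and says of the later stall “that matters little this early”.

The flask reaches its highest intermediate, 92.3 %, at 3.16 h, with 1.65 % substrate and 6.02 % target beside it. By 50.0 h this flask is down to 69.3 % intermediate, so it is to be stopped near the peak.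

    substrate + free catalyst → free catalyst + intermediate (k = 0.0120 L mol⁻¹ s⁻¹)
    partner + second catalyst + intermediate ⇌ second catalyst + target (K = 3.20 L mol⁻¹, k = 4.40 × 10⁻⁴ L² mol⁻² s⁻¹)
    second catalyst → spent catalyst (k = 1.10 × 10⁻⁵ s⁻¹)
    substrate + target → side product (k = 2.20 × 10⁻⁵ L mol⁻¹ s⁻¹)

The peak count carries to the neighbour flask with 4.8 mol% of second catalyst. Scaled by loading, its drain is a quarter of this flask's, 0.00574 h⁻¹, so in my count the fill there needs 7.81 half-lives. My count moves its peak to 4.20 h, and drain times time leaves 97.6 % intermediate. That neighbour flask's simulated highest intermediate stands at 97.3 %.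

The earlier runs and the new flask are calculated from invented constants; the scatter is artificial.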